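The 2,2-dimethyl-2H-pyran ring is disconnected across C3–C4 and O1–C2 (chromene numbering). This leads back to a dearomatised 6-formyl-2-benzoylphloroglucinol, whose quaternary carbon already carries the prenyl group and the (R)-configured acid chain, and to (2-methylprop-1-en-1-yl)boronic acid. In the key step an amine-mediated borono-Mannich alkenyl transfer to the formyl carbon, loss of the amine and oxa-6π electrocyclisation make both bonds in one operation. It exploits the formyl group on C4a lying beside the enolic oxygen on C8a of the dienone ring. The chain comes from an auxiliary-controlled alkylation, the quaternary centre from a palladium-catalysed asymmetric dearomative prenylation.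

Key step: step 8

Assumption 1: enolised triketones are drawn as one tautomer and CIP descriptors refer to that tautomer; the quaternary carbon is 1R in 16 and 8S in 21–23 with the same spatial arrangement.
Assumption 2: the (R,R) antipode of the ligand in step 7 is taken as the one that delivers prenyl to the required face; if a first run shows the opposite sense, the (S,S) antipode is used under the same conditions.
Assumption 3: compounds 5, 15 and 17 are taken as catalogue chemicals.

Step 1
Reactants: 1 (4S)-4-benzyl-1,3-oxazolidin-2-one; 2 3-methylbut-2-enoyl chloride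
Product: 4 (4S)-4-benzyl-3-(3-methylbut-2-enoyl)-1,3-oxazolidin-2-one, via lithium amide 3 (not isolated)
Conditions: n-BuLi, THF, −78 °C; then 2, −78 → 0 °C
Reagents that add atoms: 3-methylbut-2-enoyl chloride (compound 2), CC(C)=CC(=O)Cl
Why: N-acylation of the lithiated oxazolidinone by the acid chloride (attachment of the Evans auxiliary) is fast at low temperature and creates no stereocentre.

Step 2
Reactants: 4 (4S)-4-benzyl-3-(3-methylbut-2-enoyl)-1,3-oxazolidin-2-one; 5 methyl (2E)-4-bromo-2-methylbut-2-enoate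
Product: 7 methyl (2E,5S)-5-[(4S)-4-benzyl-2-oxo-1,3-oxazolidine-3-carbonyl]-2,6-dimethylhepta-2,6-dienoate, via sodium dienolate 6 (not isolated)
Conditions: NaN(SiMe3)2, THF, −78 °C; then 5, −78 → −40 °C; AcOH quench at −78 °C
Reagents that add atoms: methyl (2E)-4-bromo-2-methylbut-2-enoate (compound 5), COC(=O)/C(C)=C/CBr
Why: Evans asymmetric alkylation in its deconjugative form: γ-deprotonation gives the chelated (Z)-dienolate 6, which the allylic bromide alkylates at the α-carbon on the face opposite the benzyl group, setting C5 as (S) (the later (R) centre of the chain) and generating the isopropenyl group.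

Step 3
Reactants: 7 methyl (2E,5S)-5-[(4S)-4-benzyl-2-oxo-1,3-oxazolidine-3-carbonyl]-2,6-dimethylhepta-2,6-dienoate
Product: 8 methyl (2E,5S)-5-(hydroxymethyl)-2,6-dimethylhepta-2,6-dienoate
Conditions: NaBH4, THF/H2O (4:1), 0 °C → rt
Reagents that add atoms: none
Why: Borohydride reduces the activated exocyclic imide carbonyl much faster than the conjugated α-methyl ester, so reductive removal of the auxiliary should give the primary alcohol without touching C5.

Step 4
Reactants: 8 methyl (2E,5S)-5-(hydroxymethyl)-2,6-dimethylhepta-2,6-dienoate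
Product: 9 methyl (2E,5S)-5-(iodomethyl)-2,6-dimethylhepta-2,6-dienoate
Conditions: I2, PPh3, imidazole, CH2Cl2, 0 °C → rt
Reagents that add atoms: iodine, [I][I]
Why: Appel-type iodination proceeds by SN2 displacement at the primary carbon and leaves the neighbouring stereocentre untouched.

Step 5
Reactants: 9 methyl (2E,5S)-5-(iodomethyl)-2,6-dimethylhepta-2,6-dienoate; 10 (2,4,6-trihydroxyphenyl)(phenyl)methanone
Product: 12 methyl (2E,5R)-5-[(3-benzoyl-2,4,6-trihydroxyphenyl)methyl]-2,6-dimethylhepta-2,6-dienoate, via sodium phenolate 11 (not isolated)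
Conditions: 10 (3 equiv), NaOMe (3 equiv), MeOH, rt; then 9 (1 equiv), 60 °C
Reagents that add atoms: none
Why: Direct C-alkylation of the ambident acylphloroglucinolate 11 by SN2 at the primary iodide, in which methanol hydrogen-bonds the phenoxide oxygens and favours carbon attack, the two free ring positions are equivalent, excess 10 suppresses double alkylation, and C5 is not involved (it becomes (R) only by change of CIP priorities).

Step 6
Reactants: 12 methyl (2E,5R)-5-[(3-benzoyl-2,4,6-trihydroxyphenyl)methyl]-2,6-dimethylhepta-2,6-dienoate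
Product: 14 methyl (2E,5R)-5-[(3-benzoyl-5-formyl-2,4,6-trihydroxyphenyl)methyl]-2,6-dimethylhepta-2,6-dienoate, via iminium chloride 13 (not isolated)
Conditions: POCl3, DMF, EtOAc, 0 °C → rt; then H2O, rt
Reagents that add atoms: N,N-dimethylformamide, CN(C)C=O; water, O
Why: Vilsmeier–Haack formylation (electrophilic aromatic substitution by the chloroiminium ion) occurs at the only remaining ring C–H of the highly activated phloroglucinol, and mild hydrolysis of 13 spares the acid-sensitive isopropenyl group.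

Step 7
Reactants: 14 methyl (2E,5R)-5-[(3-benzoyl-5-formyl-2,4,6-trihydroxyphenyl)methyl]-2,6-dimethylhepta-2,6-dienoate; 15 tert-butyl 2-methylbut-3-en-2-yl carbonate
Product: 16 methyl (2E,5R)-5-{[(1R)-3-benzoyl-5-formyl-2,6-dihydroxy-1-(3-methylbut-2-en-1-yl)-4-oxocyclohexa-2,5-dien-1-yl]methyl}-2,6-dimethylhepta-2,6-dienoate
Conditions: Pd2(dba)3·CHCl3 (2.5 mol%), N,N'-[(1R,2R)-cyclohexane-1,2-diyl]bis[2-(diphenylphosphanyl)benzamide] (7.5 mol%), 15 (1.2 equiv), toluene, 0 °C → rt
Reagents that add atoms: tert-butyl 2-methylbut-3-en-2-yl carbonate (compound 15), C=CC(C)(C)OC(=O)OC(C)(C)C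
Why: Tsuji–Trost asymmetric allylic alkylation used as alkylative dearomatisation: the carbonate ionises on zerovalent palladium to a π-prenyl complex, O-prenyl ethers re-ionise so that alkylation is funnelled to the only ring carbon without an acyl group, attack at the unsubstituted allyl terminus gives the linear prenyl group, and the chiral ligand pocket selects the face of the planar anion and so sets the quaternary centre (catalyst control).

Step 8
Reactants: 16 methyl (2E,5R)-5-{[(1R)-3-benzoyl-5-formyl-2,6-dihydroxy-1-(3-methylbut-2-en-1-yl)-4-oxocyclohexa-2,5-dien-1-yl]methyl}-2,6-dimethylhepta-2,6-dienoate; 17 (2-methylprop-1-en-1-yl)boronic acid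
Product: 21 methyl (2E,5R)-5-{[(8S)-6-benzoyl-7-hydroxy-2,2-dimethyl-8-(3-methylbut-2-en-1-yl)-5-oxo-5,8-dihydro-2H-chromen-8-yl]methyl}-2,6-dimethylhepta-2,6-dienoate, via iminium enolate 18 (not isolated), via allylic amine 19 (not isolated), via oxatriene 20 (not isolated)
Conditions: 17 (2 equiv), Bn2NH (0.5 equiv), 1,4-dioxane, 80 °C
Reagents that add atoms: (2-methylprop-1-en-1-yl)boronic acid (compound 17), CC(C)=CB(O)O
Why: Proposed new method: dibenzylamine condenses with the formyl group to iminium enolate 18, the boronic acid coordinates to the neighbouring enolate oxygen and hands its 2-methylpropenyl group to the iminium carbon (C3–C4 bond, amine 19), retro-Mannich loss of dibenzylamine gives oxatriene 20, and thermal disrotatory oxa-6π electrocyclisation of 20 closes the pyran ring by the O1–C2 bond; the amine turns over. The closest known reaction type is the amine-catalysed borono-Mannich (Petasis) synthesis of 2H-chromenes from salicylaldehydes and alkenylboronic acids, transferred here to the vinylogous salicylaldehyde unit (enol OH beside CHO) of a 2-formyl-1,3-dione; oxatrienes like 20 are also the known intermediates of the enal/1,3-dione condensation–electrocyclisation. No stereocentre is created (C2 carries two methyl groups, the aminated carbon of 19 becomes sp2 again) and the quaternary carbon and C5 of the chain are not touched. The selectivity needed is closure onto the C8a oxygen and not the C5 oxygen: in 20 the C5 oxygen is the enol OH of the benzoyl-chelated triketone (an enolisation that extends conjugation into the dienyl unit), whereas the C8a carbonyl next to the quaternary carbon cannot enolise and is the only ketone of the 1-oxatriene. Since this ring closure is reversible, the isomer that keeps the chelated 2-benzoyl-1,3-dione unit is also expected to be the thermodynamic one.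

Step 9
Reactants: 21 methyl (2E,5R)-5-{[(8S)-6-benzoyl-7-hydroxy-2,2-dimethyl-8-(3-methylbut-2-en-1-yl)-5-oxo-5,8-dihydro-2H-chromen-8-yl]methyl}-2,6-dimethylhepta-2,6-dienoate
Product: 23 (2E,5R)-5-{[(8S)-6-benzoyl-7-hydroxy-2,2-dimethyl-8-(3-methylbut-2-en-1-yl)-5-oxo-5,8-dihydro-2H-chromen-8-yl]methyl}-2,6-dimethylhepta-2,6-dienoic acid, via dilithium salt 22 (not isolated)
Conditions: LiOH·H2O, THF/MeOH/H2O (3:1:1), rt; then 1 M HCl to pH 3, 0 °C
Reagents that add atoms: lithium hydroxide, [Li+].[OH-]
Why: Saponification of the methyl ester, in which the enolised triketone is deprotonated first and so shielded from hydroxide, the (E)-alkene and both stereocentres are unaffected, and cold acidification of 22 avoids acid-induced cyclisation of the prenyl and isopropenyl groups.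

Compound list
1 | (4S)-4-benzyl-1,3-oxazolidin-2-one | O=C1N[C@@H](Cc2ccccc2)CO1 | starting material
2 | 3-methylbut-2-enoyl chloride | CC(C)=CC(=O)Cl | starting material
3 | lithium (4S)-4-benzyl-2-oxo-1,3-oxazolidin-3-ide | [Li+].O=C1[N-][C@@H](Cc2ccccc2)CO1 | intermediate (not isolated)
4 | (4S)-4-benzyl-3-(3-methylbut-2-enoyl)-1,3-oxazolidin-2-one | CC(C)=CC(=O)N1[C@@H](Cc2ccccc2)COC1=O | intermediate
5 | methyl (2E)-4-bromo-2-methylbut-2-enoate | COC(=O)/C(C)=C/CBr | starting material
6 | sodium (1Z)-1-[(4S)-4-benzyl-2-oxo-1,3-oxazolidin-3-yl]-3-methylbuta-1,3-dien-1-olate | [Na+].C=C(C)/C=C(\[O-])N1[C@@H](Cc2ccccc2)COC1=O | intermediate (not isolated)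
7 | methyl (2E,5S)-5-[(4S)-4-benzyl-2-oxo-1,3-oxazolidine-3-carbonyl]-2,6-dimethylhepta-2,6-dienoate | C=C(C)[C@H](C/C=C(\C)C(=O)OC)C(=O)N1[C@@H](Cc2ccccc2)COC1=O | intermediate
8 | methyl (2E,5S)-5-(hydroxymethyl)-2,6-dimethylhepta-2,6-dienoate | C=C(C)[C@H](C/C=C(\C)C(=O)OC)CO | intermediate
9 | methyl (2E,5S)-5-(iodomethyl)-2,6-dimethylhepta-2,6-dienoate | C=C(C)[C@H](C/C=C(\C)C(=O)OC)CI | intermediate
10 | (2,4,6-trihydroxyphenyl)(phenyl)methanone | O=C(c1ccccc1)c1c(O)cc(O)cc1O | starting material
11 | sodium 4-benzoyl-3,5-dihydroxyphenolate | [Na+].O=C(c1ccccc1)c1c(O)cc([O-])cc1O | intermediate (not isolated)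
12 | methyl (2E,5R)-5-[(3-benzoyl-2,4,6-trihydroxyphenyl)methyl]-2,6-dimethylhepta-2,6-dienoate | C=C(C)[C@H](C/C=C(\C)C(=O)OC)Cc1c(O)cc(O)c(C(=O)c2ccccc2)c1O | intermediate
13 | iminium chloride: 12 with CH=N+(CH3)2 Cl− on the free ring carbon (between the two OH groups remote from benzoyl) | C=C(C)[C@H](C/C=C(\C)C(=O)OC)Cc1c(O)c(C=[N+](C)C)c(O)c(C(=O)c2ccccc2)c1O.[Cl-] | intermediate (not isolated)
14 | methyl (2E,5R)-5-[(3-benzoyl-5-formyl-2,4,6-trihydroxyphenyl)methyl]-2,6-dimethylhepta-2,6-dienoate | C=C(C)[C@H](C/C=C(\C)C(=O)OC)Cc1c(O)c(C=O)c(O)c(C(=O)c2ccccc2)c1O | intermediate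
15 | tert-butyl 2-methylbut-3-en-2-yl carbonate | C=CC(C)(C)OC(=O)OC(C)(C)C | starting material
16 | methyl (2E,5R)-5-{[(1R)-3-benzoyl-5-formyl-2,6-dihydroxy-1-(3-methylbut-2-en-1-yl)-4-oxocyclohexa-2,5-dien-1-yl]methyl}-2,6-dimethylhepta-2,6-dienoate | C=C(C)[C@H](C/C=C(\C)C(=O)OC)C[C@@]1(CC=C(C)C)C(O)=C(C(=O)c2ccccc2)C(=O)C(C=O)=C1O | intermediate
17 | (2-methylprop-1-en-1-yl)boronic acid | CC(C)=CB(O)O | starting material
18 | iminium enolate: 16 with CH=N+(CH2Ph)2 in place of CHO and O− in place of the OH on the ring carbon between it and the quaternary carbon | C=C(C)[C@H](C/C=C(\C)C(=O)OC)C[C@@]1(CC=C(C)C)C(O)=C(C(=O)c2ccccc2)C(=O)C(C=[N+](Cc2ccccc2)Cc2ccccc2)=C1[O-] | intermediate (not isolated)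
19 | allylic amine: 16 with CH(NBn2)–CH=C(CH3)2 in place of CHO (both epimers at the aminated carbon) | C=C(C)[C@H](C/C=C(\C)C(=O)OC)C[C@@]1(CC=C(C)C)C(O)=C(C(=O)c2ccccc2)C(=O)C(C(C=C(C)C)N(Cc2ccccc2)Cc2ccccc2)=C1O | intermediate (not isolated)
20 | oxatriene: 3-methylbut-2-en-1-ylidene on the former formyl-bearing ring carbon, dienyl unit syn to the ketone next to the quaternary carbon, other flanking oxygen as benzoyl-chelated enol | C=C(C)[C@H](C/C=C(\C)C(=O)OC)C[C@@]1(CC=C(C)C)C(=O)C(C(=O)c2ccccc2)=C(O)C(=C/C=C(C)C)/C1=O | intermediate (not isolated)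
21 | methyl (2E,5R)-5-{[(8S)-6-benzoyl-7-hydroxy-2,2-dimethyl-8-(3-methylbut-2-en-1-yl)-5-oxo-5,8-dihydro-2H-chromen-8-yl]methyl}-2,6-dimethylhepta-2,6-dienoate | C=C(C)[C@H](C/C=C(\C)C(=O)OC)C[C@@]1(CC=C(C)C)C(O)=C(C(=O)c2ccccc2)C(=O)C2=C1OC(C)(C)C=C2 | intermediate
22 | dilithium salt of 23 (carboxylate and triketone enolate) | [Li+].[Li+].C=C(C)[C@H](C/C=C(\C)C(=O)[O-])C[C@@]1(CC=C(C)C)C([O-])=C(C(=O)c2ccccc2)C(=O)C2=C1OC(C)(C)C=C2 | intermediate (not isolated)
23 | (2E,5R)-5-{[(8S)-6-benzoyl-7-hydroxy-2,2-dimethyl-8-(3-methylbut-2-en-1-yl)-5-oxo-5,8-dihydro-2H-chromen-8-yl]methyl}-2,6-dimethylhepta-2,6-dienoic acid | C=C(C)[C@H](C/C=C(\C)C(=O)O)C[C@@]1(CC=C(C)C)C(O)=C(C(=O)c2ccccc2)C(=O)C2=C1OC(C)(C)C=C2 | target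

Total step count: 9. Longest linear sequence: 9 steps (1 to 23; 10, 15 and 17 enter as purchased materials).

Steps most likely to fail

Step 8 (the proposed new method). The alkenyl transfer from boron may stall at the weakly electrophilic vinylogous amide, or ring closure may take the other oxygen. The fallback makes the same two bonds one stage earlier by known chemistry and sets out from 14, a true salicylaldehyde. Condensation of 14 with 17 and Bn2NH (1,4-dioxane, 90 °C; borono-Mannich chromene synthesis) should give methyl (2E,5R)-5-[(6-benzoyl-5,7-dihydroxy-2,2-dimethyl-2H-chromen-8-yl)methyl]-2,6-dimethylhepta-2,6-dienoate F1, which is separated from any product of closure onto the other phenol oxygen. F1 is then prenylated at C8 with 15 under the palladium conditions of step 7, which dearomatises the ring and sets the quaternary centre; the route is rejoined at 21.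

Step 5. O-alkylation of the phenoxide, slow substitution at the β-branched primary carbon, or double alkylation may dominate. The fallback forms the aryl–CH2 bond by cross-coupling and sets out from 10 and 9. Bromination of 10 (NBS, MeCN, 0 °C) gives (3-bromo-2,4,6-trihydroxyphenyl)(phenyl)methanone F2, and acetylation (Ac2O, pyridine) gives 2-benzoyl-4-bromobenzene-1,3,5-triyl triacetate F3. Iodide 9 is converted with Zn dust and LiCl in THF into iodo[(2S,4E)-6-methoxy-5-methyl-6-oxo-2-(prop-1-en-2-yl)hex-4-en-1-yl]zinc F4. Negishi coupling of F3 and F4 (Pd(OAc)2, SPhos, THF, 50 °C) gives methyl (2E,5R)-5-[(2,4,6-triacetoxy-3-benzoylphenyl)methyl]-2,6-dimethylhepta-2,6-dienoate F5. Methanolysis of the aryl acetates (K2CO3, MeOH, 0 °C) rejoins the route at 12.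

Step 7. Facial selectivity at the planar anion may be poor, or attack may occur at the substituted allyl terminus (reverse prenylation). The fallback gives up catalyst control and sets out from 14. Alkylation with 1-bromo-3-methylbut-2-ene (NaOMe, MeOH, 0 °C) should give 16 together with its epimer at the quaternary carbon, methyl (2E,5R)-5-{[(1S)-3-benzoyl-5-formyl-2,6-dihydroxy-1-(3-methylbut-2-en-1-yl)-4-oxocyclohexa-2,5-dien-1-yl]methyl}-2,6-dimethylhepta-2,6-dienoate F6. The two diastereomers are separated by preparative HPLC and the route is rejoined at 16.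

Further compounds
F1 | step 8 | methyl (2E,5R)-5-[(6-benzoyl-5,7-dihydroxy-2,2-dimethyl-2H-chromen-8-yl)methyl]-2,6-dimethylhepta-2,6-dienoate | C=C(C)[C@H](C/C=C(\C)C(=O)OC)Cc1c(O)c(C(=O)c2ccccc2)c(O)c2c1OC(C)(C)C=C2
F2 | step 5 | (3-bromo-2,4,6-trihydroxyphenyl)(phenyl)methanone | O=C(c1ccccc1)c1c(O)cc(O)c(Br)c1O
F3 | step 5 | 2-benzoyl-4-bromobenzene-1,3,5-triyl triacetate | CC(=O)Oc1cc(OC(C)=O)c(C(=O)c2ccccc2)c(OC(C)=O)c1Br
F4 | step 5 | iodo[(2S,4E)-6-methoxy-5-methyl-6-oxo-2-(prop-1-en-2-yl)hex-4-en-1-yl]zinc | C=C(C)[C@H](C/C=C(\C)C(=O)OC)C[Zn]I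
F5 | step 5 | methyl (2E,5R)-5-[(2,4,6-triacetoxy-3-benzoylphenyl)methyl]-2,6-dimethylhepta-2,6-dienoate | C=C(C)[C@H](C/C=C(\C)C(=O)OC)Cc1c(OC(C)=O)cc(OC(C)=O)c(C(=O)c2ccccc2)c1OC(C)=O
F6 | step 7 | methyl (2E,5R)-5-{[(1S)-3-benzoyl-5-formyl-2,6-dihydroxy-1-(3-methylbut-2-en-1-yl)-4-oxocyclohexa-2,5-dien-1-yl]methyl}-2,6-dimethylhepta-2,6-dienoate | C=C(C)[C@H](C/C=C(\C)C(=O)OC)C[C@]1(CC=C(C)C)C(O)=C(C(=O)c2ccccc2)C(=O)C(C=O)=C1O
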